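Lutein 5,6-epoxide dipalmitate is cut at the C10–C11 single bond, the sp2–sp2 link between the C7–C10 diene on the epoxidised cyclohexane (ring A) and the C11–C7′ heptaene that ends at the cyclohexene (ring B). A Suzuki–Miyaura coupling of a 14-carbon (1E,3E)-dienyl iodide, which already holds the anti 5,6-epoxide and its palmitate, with a 26-carbon all-E heptaenyl pinacol boronate, which holds the ring B palmitate, forms this bond with retention of both alkene geometries and gives the finished diester in one operation, without protecting groups. The iodide stems from (4R,6R)-actinol, the boronate from (R)-α-ionone and 2,7-dimethylocta-2,4,6-trienedial.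

Key step: step 17

Remark: positions are given in carotenoid numbering (ring A C1–C6, chain C7–C15, primed numbers for the ring B half); (4R,6R)-actinol, (R)-α-ionone, 2,7-dimethylocta-2,4,6-trienedial, the dichloromethyl pinacol boronate and the candidate P450 enzymes (expressed from known genes) are taken as obtainable.

Step 1
Reactants: 1 (4R,6R)-4-hydroxy-2,2,6-trimethylcyclohexan-1-one ((4R,6R)-actinol); 2 hexadecanoyl chloride (palmitoyl chloride)
Product: 3 (1R,5R)-3,3,5-trimethyl-4-oxocyclohexyl hexadecanoate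
Conditions: pyridine, DMAP (cat.), CH2Cl2, 0 °C → rt
Reagents that add atoms: none
Why: DMAP-catalysed acylation of the unhindered secondary alcohol with the acid chloride installs the first palmitate at the outset, so that the ester itself stands in for a protecting group and the C3 carbinol centre is carried on unchanged.

Step 2
Reactants: 3 (1R,5R)-3,3,5-trimethyl-4-oxocyclohexyl hexadecanoate
Product: 4 (1R)-3,5,5-trimethyl-4-[(trifluoromethanesulfonyl)oxy]cyclohex-3-en-1-yl hexadecanoate
Conditions: Tf2O, 2,6-di-tert-butyl-4-methylpyridine, CH2Cl2, 0 °C → rt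
Reagents that add atoms: triflic anhydride, O=S(=O)(OS(=O)(=O)C(F)(F)F)C(F)(F)F
Why: O-triflation of the ketone and loss of its only α-hydrogen (at C5) to the hindered pyridine is the standard enol triflate synthesis, it can give only the tetrasubstituted C5=C6 enol triflate, and the non-nucleophilic conditions leave the ester untouched while the C5 stereocentre is erased on purpose.

Step 3
Reactants: 4 (1R)-3,5,5-trimethyl-4-[(trifluoromethanesulfonyl)oxy]cyclohex-3-en-1-yl hexadecanoate
Product: 5 (1R)-4-formyl-3,5,5-trimethylcyclohex-3-en-1-yl hexadecanoate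
Conditions: Pd(OAc)2 (cat.), Ph2P(CH2)3PPh2 (cat.), CO (1 atm), Et3SiH, Et3N, DMF, 70 °C
Reagents that add atoms: carbon monoxide, [C-]#[O+]
Why: Palladium-catalysed reductive carbonylation (formylation) of an enol triflate runs by oxidative addition, CO insertion and hydride transfer from the silane to the acylpalladium, and it brings in C7 at the aldehyde level without a reagent that would attack the ester.

Step 4
Reactants: 5 (1R)-4-formyl-3,5,5-trimethylcyclohex-3-en-1-yl hexadecanoate
Product: 6 (1R)-4-(hydroxymethyl)-3,5,5-trimethylcyclohex-3-en-1-yl hexadecanoate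
Conditions: NaBH4, CeCl3·7H2O, MeOH, −20 → 0 °C
Reagents that add atoms: none
Why: Luche reduction gives clean 1,2-reduction of the hindered enal to the primary allylic alcohol within minutes at low temperature, conditions under which the palmitate should not be reduced.

Step 5
Reactants: 6 (1R)-4-(hydroxymethyl)-3,5,5-trimethylcyclohex-3-en-1-yl hexadecanoate
Product: 7 (1R,3S,6R)-6-(hydroxymethyl)-1,5,5-trimethyl-7-oxabicyclo[4.1.0]heptan-3-yl hexadecanoate (epoxide oxygen anti to the ester)
Conditions: Ti(OiPr)4, D-(−)-diethyl tartrate, t-BuOOH, 4 Å molecular sieves, CH2Cl2, −20 °C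
Reagents that add atoms: tert-butyl hydroperoxide, CC(C)(C)OO
Why: Katsuki–Sharpless asymmetric epoxidation of the primary allylic alcohol is reagent-controlled, and with D-(−)-diethyl tartrate the peroxide oxygen should be delivered to the face of the tetrasubstituted C5=C6 bond anti to the C3 ester, which sets C5 and C6 together in the arrangement of the target (5R,6S there).

Step 6
Reactants: 7 (1R,3S,6R)-6-(hydroxymethyl)-1,5,5-trimethyl-7-oxabicyclo[4.1.0]heptan-3-yl hexadecanoate
Product: 8 (1R,3S,6S)-6-formyl-1,5,5-trimethyl-7-oxabicyclo[4.1.0]heptan-3-yl hexadecanoate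
Conditions: (n-Pr)4N[RuO4] (cat.), N-methylmorpholine N-oxide, 4 Å molecular sieves, CH2Cl2, rt
Reagents that add atoms: none
Why: Ley–Griffith oxidation is neutral, so the primary alcohol should be oxidised to the non-enolisable aldehyde without opening of the acid-labile tetrasubstituted epoxide or loss of the ester.

Step 7
Reactants: 9 prop-2-yn-1-ol
Product: 11 (2E)-3-iodo-2-methylprop-2-en-1-ol, via alkenylalane 10 (not isolated)
Conditions: AlMe3, Cp2ZrCl2 (cat.), CH2Cl2, 0 °C → rt; then I2, THF, −30 → 0 °C
Reagents that add atoms: trimethylaluminium, C[Al](C)C; iodine, II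
Why: Negishi zirconium-catalysed carboalumination adds methyl and aluminium syn across the alkyne with aluminium on the terminal carbon, and iodinolysis of the C–Al bond with retention fixes the E trisubstituted vinyl iodide that becomes C9=C10.

Step 8
Reactants: 11 (2E)-3-iodo-2-methylprop-2-en-1-ol
Product: 12 (1E)-3-bromo-1-iodo-2-methylprop-1-ene
Conditions: PBr3, Et2O, 0 °C
Reagents that add atoms: phosphorus tribromide, BrP(Br)Br
Why: SN2 displacement of the activated primary allylic alcohol by bromide is a standard allylic bromination that touches neither the vinyl iodide nor its geometry.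

Step 9
Reactants: 12 (1E)-3-bromo-1-iodo-2-methylprop-1-ene
Product: 13 diethyl [(2E)-3-iodo-2-methylprop-2-en-1-yl]phosphonate
Conditions: P(OEt)3 (neat), 100 °C
Reagents that add atoms: triethyl phosphite, CCOP(OCC)OCC
Why: Michaelis–Arbuzov reaction of the primary allylic bromide gives the allylic phosphonate, the sp2 C–I bond being inert to the phosphite without a metal catalyst.

Step 10
Reactants: 8 (1R,3S,6S)-6-formyl-1,5,5-trimethyl-7-oxabicyclo[4.1.0]heptan-3-yl hexadecanoate; 13 diethyl [(2E)-3-iodo-2-methylprop-2-en-1-yl]phosphonate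
Product: 15 (1R,3S,6S)-6-[(1E,3E)-4-iodo-3-methylbuta-1,3-dien-1-yl]-1,5,5-trimethyl-7-oxabicyclo[4.1.0]heptan-3-yl hexadecanoate, via potassium phosphonate carbanion 14 (not isolated)
Conditions: 13, KN(SiMe3)2 (one equivalent), THF, −78 °C; then 8, −78 °C → rt
Reagents that add atoms: none
Why: Horner–Wadsworth–Emmons olefination of the non-enolisable aldehyde with the α-carbanion of the allylic phosphonate should form C7=C8 with E selectivity, the C9=C10 geometry and the C–I bond being retained and the single equivalent of base sparing the ester.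

Step 11
Reactants: 16 (R)-α-ionone, (3E)-4-[(1R)-2,6,6-trimethylcyclohex-2-en-1-yl]but-3-en-2-one
Product: 17 (3R,6R)-3-hydroxy-α-ionone, (3E)-4-[(1R,4R)-4-hydroxy-2,6,6-trimethylcyclohex-2-en-1-yl]but-3-en-2-one
Conditions: self-sufficient cytochrome P450 (the enzyme is chosen by screening for the 3′R alcohol), NADP+ (cat.), glucose dehydrogenase, D-glucose, air, phosphate buffer pH 7.5, 25 °C
Reagents that add atoms: dioxygen, O=O
Why: Enzymatic allylic C–H hydroxylation (hydrogen abstraction and oxygen rebound at the haem iron–oxo species) of α-ionone by P450 enzymes is known to occur at C3′, and with one that delivers oxygen trans to the C6′ side chain, the binding orientation in the active site should set C3′ as R from the 6′R substrate.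

Step 12
Reactants: 17 (3R,6R)-3-hydroxy-α-ionone; 2 hexadecanoyl chloride
Product: 18 (1R,4R)-3,5,5-trimethyl-4-[(1E)-3-oxobut-1-en-1-yl]cyclohex-2-en-1-yl hexadecanoate
Conditions: pyridine, DMAP (cat.), CH2Cl2, 0 °C → rt
Reagents that add atoms: none
Why: DMAP-catalysed acylation occurs at oxygen with retention at C3′ under buffered conditions that do not ionise the allylic C–O bond, and the ester then shields this position through the acidic step that follows.

Step 13
Reactants: 18 (1R,4R)-3,5,5-trimethyl-4-[(1E)-3-oxobut-1-en-1-yl]cyclohex-2-en-1-yl hexadecanoate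
Product: 19 (1R,4R)-4-[(1E)-3-hydroxy-3-methylpenta-1,4-dien-1-yl]-3,5,5-trimethylcyclohex-2-en-1-yl hexadecanoate (both epimers at the new carbinol carbon)
Conditions: CH2=CHMgBr (slight excess), THF, −78 °C; aq. NH4Cl
Reagents that add atoms: vinylmagnesium bromide, C=C[Mg]Br
Why: Grignard 1,2-addition to the methyl ketone is much faster than attack on the hindered secondary ester at −78 °C, and the new C9′ carbinol centre is formed as a mixture of no consequence because it is destroyed in the next step.

Step 14
Reactants: 19 (1R,4R)-4-[(1E)-3-hydroxy-3-methylpenta-1,4-dien-1-yl]-3,5,5-trimethylcyclohex-2-en-1-yl hexadecanoate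
Product: 20 [(2E,4E)-5-[(1R,4R)-4-(hexadecanoyloxy)-2,6,6-trimethylcyclohex-2-en-1-yl]-3-methylpenta-2,4-dien-1-yl]triphenylphosphonium bromide
Conditions: PPh3·HBr, CH2Cl2, 0 °C → rt; crystallisation
Reagents that add atoms: triphenylphosphine hydrobromide, [Br-].c1ccccc1[PH+](c1ccccc1)c1ccccc1
Why: Ionisation of the tertiary bis-allylic alcohol by the mild acid gives a pentadienyl cation that triphenylphosphine captures at the terminal carbon (SN1′-type allylic transposition, the classical route to dienyl Wittig salts), while the far less basic allylic ester should not ionise.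

Step 15
Reactants: 20 the phosphonium bromide of step 14; 21 (2E,4E,6E)-2,7-dimethylocta-2,4,6-trienedial
Product: 23 (1R,4R)-3,5,5-trimethyl-4-[(1E,3E,5E,7E,9E,11E)-3,7,12-trimethyl-13-oxotrideca-1,3,5,7,9,11-hexaen-1-yl]cyclohex-2-en-1-yl hexadecanoate, via phosphorus ylide 22 (not isolated)
Conditions: NaN(SiMe3)2 (one equivalent), THF, −78 °C; 21 (excess), −78 → 0 °C; then heptane, 80 °C
Reagents that add atoms: none
Why: Wittig olefination with the semi-stabilised allylic ylide and an excess of the symmetrical dialdehyde should stop at mono-condensation (the remaining aldehyde is deactivated by the longer conjugation), and the hindered 11′Z isomer formed alongside is converted thermally into the all-E aldehyde.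

Step 16
Reactants: 23 the all-E hexaenal of step 15
Product: 24 (1R,4R)-3,5,5-trimethyl-4-[(1E,3E,5E,7E,9E,11E,13E)-3,7,12-trimethyl-14-(4,4,5,5-tetramethyl-1,3,2-dioxaborolan-2-yl)tetradeca-1,3,5,7,9,11,13-heptaen-1-yl]cyclohex-2-en-1-yl hexadecanoate
Conditions: Cl2CHB(pin), CrCl2, LiI, THF, rt, dark
Reagents that add atoms: 2-(dichloromethyl)-4,4,5,5-tetramethyl-1,3,2-dioxaborolane, ClC(Cl)B1OC(C)(C)C(C)(C)O1
Why: Takai–Utimoto olefination with the geminal dichromium reagent formed from the dihalomethylboronate adds chemoselectively to the aldehyde and eliminates to the E alkenyl pinacol boronate, adding the one carbon C11 while ester and polyene stay untouched.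

Step 17
Reactants: 15 the epoxy dienyl iodide of step 10; 24 the heptaenyl pinacol boronate of step 16
Product: 25 (3S,5R,6S,3′R,6′R)-5,6-epoxy-5,6-dihydro-β,ε-carotene-3,3′-diyl dihexadecanoate (lutein 5,6-epoxide dipalmitate)
Conditions: Pd(PPh3)4 (cat.), TlOEt, THF/H2O, rt, dark, argon
Reagents that add atoms: none
Why: Suzuki–Miyaura cross-coupling: zerovalent palladium inserts into the C10–I bond of 15 with retention, TlOEt turns the pinacol boronate 24 into an ate complex and removes iodide from palladium as insoluble TlI so that the C11 alkenyl group is transferred with retention, and reductive elimination forms the C10–C11 sp2–sp2 bond. The closest known reaction type is the thallium-accelerated coupling of alkenyl iodides with alkenylboron compounds used to assemble sensitive polyenes at room temperature. No ring is closed and no stereocentre is created; the stereochemical content is the transfer of the E geometry at C9=C10 and C11=C12, which is secured because both partners are configurationally defined and the catalytic cycle is stereospecific. The chemoselectivity needed is reaction at C–I and C–B only, and the substrate secures it because the other functions are a base-stable tetrasubstituted epoxide, two hindered secondary palmitates that should survive brief contact with the mild base, and a polyene that is protected by darkness and argon. The step joins a 14-carbon and a 26-carbon fragment and gives the complete diester, so nothing remains to be done after it.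

Compound list
1 | (4R,6R)-4-hydroxy-2,2,6-trimethylcyclohexan-1-one ((4R,6R)-actinol) | O[C@H]1CC(C)(C)C(=O)[C@H](C)C1 | starting material
2 | hexadecanoyl chloride (palmitoyl chloride) | CCCCCCCCCCCCCCCC(=O)Cl | starting material
3 | (1R,5R)-3,3,5-trimethyl-4-oxocyclohexyl hexadecanoate | CCCCCCCCCCCCCCCC(=O)O[C@H]1CC(C)(C)C(=O)[C@H](C)C1 | intermediate
4 | (1R)-3,5,5-trimethyl-4-[(trifluoromethanesulfonyl)oxy]cyclohex-3-en-1-yl hexadecanoate | CCCCCCCCCCCCCCCC(=O)O[C@H]1CC(C)(C)C(OS(=O)(=O)C(F)(F)F)=C(C)C1 | intermediate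
5 | (1R)-4-formyl-3,5,5-trimethylcyclohex-3-en-1-yl hexadecanoate | CCCCCCCCCCCCCCCC(=O)O[C@H]1CC(C)(C)C(C=O)=C(C)C1 | intermediate
6 | (1R)-4-(hydroxymethyl)-3,5,5-trimethylcyclohex-3-en-1-yl hexadecanoate | CCCCCCCCCCCCCCCC(=O)O[C@H]1CC(C)(C)C(CO)=C(C)C1 | intermediate
7 | (1R,3S,6R)-6-(hydroxymethyl)-1,5,5-trimethyl-7-oxabicyclo[4.1.0]heptan-3-yl hexadecanoate | CCCCCCCCCCCCCCCC(=O)O[C@H]1CC(C)(C)[C@]2(CO)O[C@]2(C)C1 | intermediate
8 | (1R,3S,6S)-6-formyl-1,5,5-trimethyl-7-oxabicyclo[4.1.0]heptan-3-yl hexadecanoate | CCCCCCCCCCCCCCCC(=O)O[C@H]1CC(C)(C)[C@]2(C=O)O[C@]2(C)C1 | intermediate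
9 | prop-2-yn-1-ol | C#CCO | starting material
10 | dimethylaluminium (2E)-3-(dimethylalumanyl)-2-methylprop-2-en-1-olate (alkenylalane) | C[Al](C)OC/C(C)=C/[Al](C)C | intermediate
11 | (2E)-3-iodo-2-methylprop-2-en-1-ol | OC/C(C)=C/I | intermediate
12 | (1E)-3-bromo-1-iodo-2-methylprop-1-ene | BrC/C(C)=C/I | intermediate
13 | diethyl [(2E)-3-iodo-2-methylprop-2-en-1-yl]phosphonate | CCOP(=O)(OCC)C/C(C)=C/I | intermediate
14 | potassium salt of the α-carbanion of 13 | [K+].CCOP(=O)(OCC)[CH-]/C(C)=C/I | intermediate
15 | (1R,3S,6S)-6-[(1E,3E)-4-iodo-3-methylbuta-1,3-dien-1-yl]-1,5,5-trimethyl-7-oxabicyclo[4.1.0]heptan-3-yl hexadecanoate | CCCCCCCCCCCCCCCC(=O)O[C@H]1CC(C)(C)[C@]2(/C=C/C(C)=C/I)O[C@]2(C)C1 | intermediate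
16 | (R)-α-ionone | CC(=O)/C=C/[C@H]1C(C)=CCCC1(C)C | starting material
17 | (3R,6R)-3-hydroxy-α-ionone | CC(=O)/C=C/[C@H]1C(C)=C[C@H](O)CC1(C)C | intermediate
18 | (1R,4R)-3,5,5-trimethyl-4-[(1E)-3-oxobut-1-en-1-yl]cyclohex-2-en-1-yl hexadecanoate | CC(=O)/C=C/[C@H]1C(C)=C[C@H](OC(=O)CCCCCCCCCCCCCCC)CC1(C)C | intermediate
19 | (1R,4R)-4-[(1E)-3-hydroxy-3-methylpenta-1,4-dien-1-yl]-3,5,5-trimethylcyclohex-2-en-1-yl hexadecanoate (epimers at the carbinol carbon) | C=CC(C)(O)/C=C/[C@H]1C(C)=C[C@H](OC(=O)CCCCCCCCCCCCCCC)CC1(C)C | intermediate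
20 | [(2E,4E)-5-[(1R,4R)-4-(hexadecanoyloxy)-2,6,6-trimethylcyclohex-2-en-1-yl]-3-methylpenta-2,4-dien-1-yl]triphenylphosphonium bromide | [Br-].c1ccccc1[P+](c1ccccc1)(c1ccccc1)C/C=C(C)/C=C/[C@H]1C(C)=C[C@H](OC(=O)CCCCCCCCCCCCCCC)CC1(C)C | intermediate
21 | (2E,4E,6E)-2,7-dimethylocta-2,4,6-trienedial | O=C/C(C)=C/C=C/C=C(C)/C=O | starting material
22 | phosphorus ylide of 20 | c1ccccc1P(c1ccccc1)(c1ccccc1)=C/C=C(C)/C=C/[C@H]1C(C)=C[C@H](OC(=O)CCCCCCCCCCCCCCC)CC1(C)C | intermediate
23 | (1R,4R)-3,5,5-trimethyl-4-[(1E,3E,5E,7E,9E,11E)-3,7,12-trimethyl-13-oxotrideca-1,3,5,7,9,11-hexaen-1-yl]cyclohex-2-en-1-yl hexadecanoate | O=C/C(C)=C/C=C/C=C(C)/C=C/C=C(C)/C=C/[C@H]1C(C)=C[C@H](OC(=O)CCCCCCCCCCCCCCC)CC1(C)C | intermediate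
24 | (1R,4R)-3,5,5-trimethyl-4-[(1E,3E,5E,7E,9E,11E,13E)-3,7,12-trimethyl-14-(4,4,5,5-tetramethyl-1,3,2-dioxaborolan-2-yl)tetradeca-1,3,5,7,9,11,13-heptaen-1-yl]cyclohex-2-en-1-yl hexadecanoate | CC1(C)OB(OC1(C)C)/C=C/C(C)=C/C=C/C=C(C)/C=C/C=C(C)/C=C/[C@H]1C(C)=C[C@H](OC(=O)CCCCCCCCCCCCCCC)CC1(C)C | intermediate
25 | (3S,5R,6S,3′R,6′R)-5,6-epoxy-5,6-dihydro-β,ε-carotene-3,3′-diyl dihexadecanoate | CCCCCCCCCCCCCCCC(=O)O[C@H]1CC(C)(C)[C@]2(/C=C/C(C)=C/C=C/C(C)=C/C=C/C=C(C)/C=C/C=C(C)/C=C/[C@H]3C(C)=C[C@H](OC(=O)CCCCCCCCCCCCCCC)CC3(C)C)O[C@]2(C)C1 | target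

Total step count: 17. Longest linear sequence: 8 steps (steps 1, 2, 3, 4, 5, 6, 10 and 17, from 1 to 25).

Steps most likely to fail

Step 17. Hydrolysis of the palmitates or protodeboronation of the heptaenylboronate under the aqueous thallium base, or loss of E geometry in the polyene at palladium, may erode the coupling. The fallback sets out from 23 and comes back at 25. Dibromomethane is lithiated (LiN(iPr)2, THF, −95 °C) and quenched with Bu3SnCl to give tributyl(dibromomethyl)stannane F1. Chromium-mediated olefination of 23 with this reagent (CrCl2, LiI, THF/DMF) should give the E alkenylstannane, the 26-carbon tributylstannane F2. Base-free Stille coupling of it with 15 (Pd2(dba)3, AsPh3, N-methylpyrrolidone, rt to 40 °C) then forms the same C10–C11 bond and gives 25 without any basic reagent.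

Step 3. Hydride transfer to the hindered vinylpalladium before CO has inserted, that is reduction of the triflate to the alkene, may compete with formylation. The fallback sets out from 4 and comes back at 6. Hydroxycarbonylation of 4 (Pd(OAc)2, 1,1′-bis(diphenylphosphino)ferrocene, CO, KOAc, DMSO, aqueous work-up), which has no hydride source, should give (4R)-4-(hexadecanoyloxy)-2,6,6-trimethylcyclohex-1-ene-1-carboxylic acid F3. BH3·SMe2 then reduces the acid in preference to the ester and gives 6 directly.

Step 11. Incomplete turnover, over-oxidation at C3′ to the ketone or poor mass transfer of the sparingly soluble substrate may make the enzymatic hydroxylation impractical. The fallback sets out from 16 and comes back at 18. Ketalisation of 16 (ethylene glycol, HC(OMe)3, TsOH cat.) gives 2-methyl-2-[(E)-2-[(1R)-2,6,6-trimethylcyclohex-2-en-1-yl]ethenyl]-1,3-dioxolane F4. Allylic oxidation (t-BuOOH, dirhodium tetracaprolactamate Rh2(cap)4 cat., K2CO3) gives the 3′-oxo ketal F5. Luche reduction is expected to give mainly the cis alcohol F6, because hydride enters anti to the pseudo-axial C1′ methyl group. Mitsunobu esterification with palmitic acid (PPh3, diisopropyl azodicarboxylate) inverts C3′ and installs the ester in one operation to give the trans palmitate ketal F7; any trans alcohol present is simply acylated with 2 to the same ester. Mild deketalisation (pyridinium tosylate, wet acetone) returns to 18.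

Further compounds
F1 | step 17 | tributyl(dibromomethyl)stannane | CCCC[Sn](CCCC)(CCCC)C(Br)Br
F2 | step 17 | (1R,4R)-3,5,5-trimethyl-4-[(1E,3E,5E,7E,9E,11E,13E)-3,7,12-trimethyl-14-(tributylstannyl)tetradeca-1,3,5,7,9,11,13-heptaen-1-yl]cyclohex-2-en-1-yl hexadecanoate | CCCC[Sn](CCCC)(CCCC)/C=C/C(C)=C/C=C/C=C(C)/C=C/C=C(C)/C=C/[C@H]1C(C)=C[C@H](OC(=O)CCCCCCCCCCCCCCC)CC1(C)C
F3 | step 3 | (4R)-4-(hexadecanoyloxy)-2,6,6-trimethylcyclohex-1-ene-1-carboxylic acid | CCCCCCCCCCCCCCCC(=O)O[C@H]1CC(C)(C)C(C(=O)O)=C(C)C1
F4 | step 11 | 2-methyl-2-[(E)-2-[(1R)-2,6,6-trimethylcyclohex-2-en-1-yl]ethenyl]-1,3-dioxolane | CC1(OCCO1)/C=C/[C@H]1C(C)=CCCC1(C)C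
F5 | step 11 | (4R)-3,5,5-trimethyl-4-[(E)-2-(2-methyl-1,3-dioxolan-2-yl)ethenyl]cyclohex-2-en-1-one | CC1(OCCO1)/C=C/[C@H]1C(C)=CC(=O)CC1(C)C
F6 | step 11 | (1S,4R)-3,5,5-trimethyl-4-[(E)-2-(2-methyl-1,3-dioxolan-2-yl)ethenyl]cyclohex-2-en-1-ol (cis) | CC1(OCCO1)/C=C/[C@H]1C(C)=C[C@@H](O)CC1(C)C
F7 | step 11 | (1R,4R)-3,5,5-trimethyl-4-[(E)-2-(2-methyl-1,3-dioxolan-2-yl)ethenyl]cyclohex-2-en-1-yl hexadecanoate (trans) | CC1(OCCO1)/C=C/[C@H]1C(C)=C[C@H](OC(=O)CCCCCCCCCCCCCCC)CC1(C)C
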